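**Plan**
- Cuts: O2–C3 (ring A) and C4a=C8a (ring B) are cut together, opening the bicycle to an acyclic hydroxy diketone. The chain is then cut at C4a–C4, C8–C8a, C6–C5 and C6=C7.
- Enabling feature: the tetrasubstituted C4a=C8a alkene shared by rings A and B is the aldol-condensation retron of a C8 ketone and a C4a ynone carbonyl. Once formed, it holds the C1 hydroxymethyl group cis to the C4≡C3 alkyne, with oxygen six atoms from C3.
- Forward: the chain is built linearly from ethyl 3-oxodecanoate (Wittig, allyl opening of an epoxide, acetate aldol, acetylide addition). Ring B and then ring A close in one flask (step 17), and two protecting groups are removed (step 18).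
- Stereochemistry: C7 comes from Sharpless epoxidation of an (E)-2-methyl allylic alcohol with D-(−)-diethyl tartrate. C6 comes from SN2 inversion when the allyl copper reagent opens that epoxide. The key step creates no stereocentre.

Key step: step 17

Remarks on the chemistry:
- Chain atoms carry the locants of the bicyclic target (C1, O2, C3, C4, C4a, C5–C8, C8a) from the start.
- The C8 carbinol (compounds 14–17, 21) and the C4a carbinol (17, 21) are carried as epimer mixtures, because both become carbonyl groups in step 15.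
- The δ-hydroxy aldehyde of step 12 is written as its six-membered lactol, the form in which it is expected to rest.
- The target is (6S,7S).

**Step 1**
Reactants: 1 ethyl 3-oxodecanoate
Product: 2 ethyl 2-(2-heptyl-1,3-dioxolan-2-yl)acetate
Conditions: HOCH2CH2OH, TsOH·H2O (cat.), PhMe, reflux, Dean–Stark
Reagents that add atoms: ethylene glycol (OCCO)
Why: Acid-catalysed ketalisation with azeotropic removal of water masks the ketone of the β-keto ester as a dioxolane, which keeps it from acting as an aldol partner in step 17.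

**Step 2**
Reactants: 2 ethyl 2-(2-heptyl-1,3-dioxolan-2-yl)acetate
Product: 3 2-(2-heptyl-1,3-dioxolan-2-yl)acetaldehyde
Conditions: i-Bu2AlH (1.1 equiv), CH2Cl2, −78 °C
Reagents that add atoms: none
Why: Partial ester reduction with i-Bu2AlH at −78 °C stops at the aluminium hemiacetal, which releases the aldehyde only on work-up.

**Step 3**
Reactants: 3 2-(2-heptyl-1,3-dioxolan-2-yl)acetaldehyde; 4 ethyl 2-(triphenylphosphoranylidene)propanoate
Product: 5 ethyl (2E)-4-(2-heptyl-1,3-dioxolan-2-yl)-2-methylbut-2-enoate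
Conditions: CH2Cl2, 23 → 40 °C
Reagents that add atoms: none
Why: Wittig olefination with the α-methyl stabilised ylide is reversible up to the oxaphosphetane and should therefore give the (E)-trisubstituted enoate.

**Step 4**
Reactants: 5 ethyl (2E)-4-(2-heptyl-1,3-dioxolan-2-yl)-2-methylbut-2-enoate
Product: 6 (2E)-4-(2-heptyl-1,3-dioxolan-2-yl)-2-methylbut-2-en-1-ol
Conditions: i-Bu2AlH (2.5 equiv), CH2Cl2, −78 °C
Reagents that add atoms: none
Why: i-Bu2AlH reduces the conjugated ester in a 1,2-sense to the allylic alcohol without touching alkene or ketal.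

**Step 5**
Reactants: 6 (2E)-4-(2-heptyl-1,3-dioxolan-2-yl)-2-methylbut-2-en-1-ol
Product: 7 [(2R,3R)-3-[(2-heptyl-1,3-dioxolan-2-yl)methyl]-2-methyloxiran-2-yl]methanol
Conditions: Ti(OiPr)4 (10 mol %), D-(−)-diethyl tartrate (12 mol %), t-BuOOH, 4 Å molecular sieves, CH2Cl2, −20 °C
Reagents that add atoms: tert-butyl hydroperoxide (CC(C)(C)OO)
Why: In the Sharpless asymmetric epoxidation the titanium tartrate complex binds the allylic hydroxyl and delivers the peroxide oxygen to one alkene face, which sets C7 (and provisionally C6) as the (2R,3R)-epoxide, the mirror image of the (2S,3S)-epoxides that L-(+)-tartrate gives with (E)-allylic alcohols.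

**Step 6**
Reactants: 7 [(2R,3R)-3-[(2-heptyl-1,3-dioxolan-2-yl)methyl]-2-methyloxiran-2-yl]methanol; 8 allylmagnesium bromide
Product: 9 (2S,3S)-3-[(2-heptyl-1,3-dioxolan-2-yl)methyl]-2-methylhex-5-ene-1,2-diol
Conditions: 8 (4 equiv), CuI (0.2 equiv), THF/Et2O, −40 → −20 °C
Reagents that add atoms: none
Why: Copper-catalysed Grignard opening of a 2-methyl-2,3-epoxy alcohol proceeds by SN2 attack at the secondary epoxide carbon because the other one is quaternary, so C6 is inverted to its final configuration while C7 keeps the one set in step 5.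

**Step 7**
Reactants: 9 (2S,3S)-3-[(2-heptyl-1,3-dioxolan-2-yl)methyl]-2-methylhex-5-ene-1,2-diol
Product: 10 (2S,3S)-3-[(2-heptyl-1,3-dioxolan-2-yl)methyl]-2-methyl-1,2-bis(triethylsilyloxy)hex-5-ene
Conditions: Et3SiOTf (2.5 equiv), 2,6-lutidine, CH2Cl2, −78 → 0 °C
Reagents that add atoms: triethylsilyl trifluoromethanesulfonate (CC[Si](CC)(CC)OS(=O)(=O)C(F)(F)F)
Why: The silyl triflate with 2,6-lutidine is reactive enough to silylate the tertiary as well as the primary hydroxyl, and a ketone dioxolane is not opened at low temperature.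

**Step 8**
Reactants: 10 (2S,3S)-3-[(2-heptyl-1,3-dioxolan-2-yl)methyl]-2-methyl-1,2-bis(triethylsilyloxy)hex-5-ene
Product: 11 (2S,3S)-3-[(2-heptyl-1,3-dioxolan-2-yl)methyl]-2-methyl-2-(triethylsilyloxy)hex-5-enal
Conditions: (COCl)2, DMSO, CH2Cl2, −78 → −40 °C; then Et3N, −78 → 0 °C
Reagents that add atoms: none
Why: Under Swern conditions a primary triethylsilyl ether is attacked at oxygen by chlorodimethylsulfonium chloride and oxidised directly to the aldehyde, whereas the hindered tertiary silyl ether should not react (selective oxidative desilylation).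

**Step 9**
Reactants: 11 (2S,3S)-3-[(2-heptyl-1,3-dioxolan-2-yl)methyl]-2-methyl-2-(triethylsilyloxy)hex-5-enal; 12 ethyl acetate
Product: 14 ethyl (4S,5S)-5-[(2-heptyl-1,3-dioxolan-2-yl)methyl]-3-hydroxy-4-methyl-4-(triethylsilyloxy)oct-7-enoate (C3 epimers), via lithium enolate of ethyl acetate 13 (not isolated)
Conditions: LiN(i-Pr)2, 12, THF, −78 °C; then 11; NH4Cl quench at −78 °C
Reagents that add atoms: none
Why: Aldol addition of the lithium ester enolate to the non-enolisable α-quaternary aldehyde brings in C8a and C1, and the uncontrolled C8 carbinol is immaterial because it becomes a ketone in step 15.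

**Step 10**
Reactants: 14 ethyl (4S,5S)-5-[(2-heptyl-1,3-dioxolan-2-yl)methyl]-3-hydroxy-4-methyl-4-(triethylsilyloxy)oct-7-enoate
Product: 15 (4S,5S)-5-[(2-heptyl-1,3-dioxolan-2-yl)methyl]-4-methyl-4-(triethylsilyloxy)oct-7-ene-1,3-diol (C3 epimers)
Conditions: LiBH4, THF/MeOH, 0 → 23 °C
Reagents that add atoms: none
Why: LiBH4 reduces the ester chemoselectively to the primary alcohol (ester reduction) and leaves alkene, ketal and silyl ether untouched.

**Step 11**
Reactants: 15 (4S,5S)-5-[(2-heptyl-1,3-dioxolan-2-yl)methyl]-4-methyl-4-(triethylsilyloxy)oct-7-ene-1,3-diol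
Product: 16 (4S,5S)-5-[(2-heptyl-1,3-dioxolan-2-yl)methyl]-4-methyl-1,4-bis(triethylsilyloxy)oct-7-en-3-ol (C3 epimers)
Conditions: Et3SiCl (1.05 equiv), imidazole, CH2Cl2, −40 → 0 °C
Reagents that add atoms: chlorotriethylsilane (CC[Si](CC)(CC)Cl)
Why: Silylation with the chlorosilane and imidazole differentiates the unhindered primary hydroxyl from the secondary one, which is flanked by the quaternary C7.

**Step 12**
Reactants: 16 (4S,5S)-5-[(2-heptyl-1,3-dioxolan-2-yl)methyl]-4-methyl-1,4-bis(triethylsilyloxy)oct-7-en-3-ol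
Product: 17 (4S,5S)-4-[(2-heptyl-1,3-dioxolan-2-yl)methyl]-5-methyl-5-(triethylsilyloxy)-6-[2-(triethylsilyloxy)ethyl]oxan-2-ol (lactol of the C4a aldehyde with the C8 hydroxyl; epimers at C2 and C6 of the oxane)
Conditions: O3, CH2Cl2, −78 °C; then PPh3, −78 → 23 °C
Reagents that add atoms: ozone ([O-][O+]=O)
Why: Ozonolysis with reductive work-up cleaves the only alkene to the C4a aldehyde, which should close onto the C8 hydroxyl as a six-membered lactol.

**Step 13**
Reactants: 18 (E)-crotonaldehyde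
Product: 19 (3E)-1,1-dibromopenta-1,3-diene
Conditions: CBr4, PPh3 (2 equiv), CH2Cl2, 0 °C
Reagents that add atoms: carbon tetrabromide (BrC(Br)(Br)Br)
Why: Corey–Fuchs dibromo-olefination (Wittig reaction of Ph3P=CBr2 formed in the flask) converts the enal into the 1,1-dibromodiene without touching the (E)-alkene.

**Step 14**
Reactants: 17 lactol (4S,5S)-4-[(2-heptyl-1,3-dioxolan-2-yl)methyl]-5-methyl-5-(triethylsilyloxy)-6-[2-(triethylsilyloxy)ethyl]oxan-2-ol; 19 (3E)-1,1-dibromopenta-1,3-diene
Product: 21 (4S,5S,10E)-5-[(2-heptyl-1,3-dioxolan-2-yl)methyl]-4-methyl-1,4-bis(triethylsilyloxy)dodec-10-en-8-yne-3,7-diol (epimers at C3 and C7), via lithium pentenynide 20 (not isolated)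
Conditions: 19 (4 equiv), n-BuLi (2.0 equiv per 19), THF, −78 → 0 °C; then 17, −78 → −20 °C; NH4Cl quench
Reagents that add atoms: none
Why: Bromine–lithium exchange, Fritsch–Buttenberg–Wiechell rearrangement and deprotonation (second stage of the Corey–Fuchs alkyne synthesis) give the lithium acetylide, whose excess opens the lactol through its hydroxy aldehyde form and adds 1,2 to the aldehyde; the C4a carbinol forms as both epimers and is oxidised next.

**Step 15**
Reactants: 21 (4S,5S,10E)-5-[(2-heptyl-1,3-dioxolan-2-yl)methyl]-4-methyl-1,4-bis(triethylsilyloxy)dodec-10-en-8-yne-3,7-diol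
Product: 22 (4S,5S,10E)-5-[(2-heptyl-1,3-dioxolan-2-yl)methyl]-4-methyl-1,4-bis(triethylsilyloxy)dodec-10-en-8-yne-3,7-dione
Conditions: Dess–Martin periodinane (3 equiv), pyridine, CH2Cl2, 0 → 23 °C
Reagents that add atoms: none
Why: Dess–Martin oxidation converts the hindered C8 carbinol and the propargylic C4a carbinol into the 1,5-diketone in one operation under buffered, non-enolising conditions that spare silyl ethers and ketal.

**Step 16**
Reactants: 22 (4S,5S,10E)-5-[(2-heptyl-1,3-dioxolan-2-yl)methyl]-4-methyl-1,4-bis(triethylsilyloxy)dodec-10-en-8-yne-3,7-dione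
Product: 23 (4S,5S,10E)-5-[(2-heptyl-1,3-dioxolan-2-yl)methyl]-1-hydroxy-4-methyl-4-(triethylsilyloxy)dodec-10-en-8-yne-3,7-dione
Conditions: HF·pyridine, pyridine, THF, 0 °C
Reagents that add atoms: none
Why: Buffered HF·pyridine cleaves the unhindered primary silyl ether much faster than the tertiary one (sterically controlled desilylation), which frees the C1 hydroxyl without touching ynone or dioxolane.

**Step 17**
Reactants: 23 (4S,5S,10E)-5-[(2-heptyl-1,3-dioxolan-2-yl)methyl]-1-hydroxy-4-methyl-4-(triethylsilyloxy)dodec-10-en-8-yne-3,7-dione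
Product: 26 (6S,7S)-6-[(2-heptyl-1,3-dioxolan-2-yl)methyl]-7-methyl-3-[(1E)-prop-1-en-1-yl]-7-(triethylsilyloxy)-6,7-dihydro-1H-isochromen-8(5H)-one, via aldol adduct 24 (not isolated), via hydroxy enynone 25 (not isolated)
Conditions: anhydrous CSA (1.0 equiv), ClCH2CH2Cl, 23 → 50 °C
Reagents that add atoms: none
Why: CSA enolises the C8 ketone, which has α-hydrogens only at C8a because C7 is quaternary, and the enol adds to the acid-activated C4a ynone carbonyl in a 6-(enolexo)-exo-trig aldol closure of ring B (24); acid-catalysed β-elimination of the tertiary propargylic hydroxyl then gives the conjugated enynone 25 with the tetrasubstituted C4a=C8a bond. In 25 the ring holds the C1 hydroxymethyl group cis to the alkyne, and the hydroxyl adds to C3 in a 6-endo-dig closure of ring A with proton delivery to C4, so that the C3=C4 enol ether forms directly without a ring allene; should the direct addition be slow, the water set free in the condensation can relay the oxygen by 1,6-hydration at C3 followed by hemiketalisation and dehydration to the same pyran. The closest known reaction types are the acid-mediated intramolecular aldol condensation of 1,5-diketones to cyclohexenones and the acid-promoted 6-endo-dig cyclisation of hydroxy ynones to pyranones. No stereocentre is created, and C6 and C7 cannot epimerise because C7 is quaternary and C6 is α to no carbonyl group. The step needs three selectivities: site of enolisation (the C5 enol of the ynone could only close a four-membered ring and returns), 1,2- over conjugate attack on the ynone (conjugate attack by C8a would need an eight-membered ring) and 6-endo over 5-exo at the alkyne (C3 is the δ-terminus of the protonated dienynone and carries the propenyl group, whereas C4 is not activated). The silyl ether on the C7 oxygen and the dioxolane keep that hydroxyl and the side-chain ketone from competing as nucleophile or aldol partner.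

**Step 18**
Reactants: 26 (6S,7S)-6-[(2-heptyl-1,3-dioxolan-2-yl)methyl]-7-methyl-3-[(1E)-prop-1-en-1-yl]-7-(triethylsilyloxy)-6,7-dihydro-1H-isochromen-8(5H)-one
Product: 27 (6S,7S)-7-hydroxy-7-methyl-6-(2-oxononyl)-3-[(1E)-prop-1-en-1-yl]-6,7-dihydro-1H-isochromen-8(5H)-one
Conditions: 1 M aq. HCl, THF, 23 °C
Reagents that add atoms: water (O)
Why: Aqueous acid hydrolyses the dioxolane and the tertiary silyl ether (acetal hydrolysis and acid desilylation), while the push–pull dienol ether, a doubly vinylogous ester, should resist and no stereocentre is enolisable.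

**Compound list**
1 | ethyl 3-oxodecanoate | CCCCCCCC(=O)CC(=O)OCC | starting material
2 | ethyl 2-(2-heptyl-1,3-dioxolan-2-yl)acetate | CCCCCCCC1(CC(=O)OCC)OCCO1 | intermediate
3 | 2-(2-heptyl-1,3-dioxolan-2-yl)acetaldehyde | CCCCCCCC1(CC=O)OCCO1 | intermediate
4 | ethyl 2-(triphenylphosphoranylidene)propanoate | CCOC(=O)C(C)=P(c1ccccc1)(c1ccccc1)c1ccccc1 | starting material
5 | ethyl (2E)-4-(2-heptyl-1,3-dioxolan-2-yl)-2-methylbut-2-enoate | CCCCCCCC1(C/C=C(\C)C(=O)OCC)OCCO1 | intermediate
6 | (2E)-4-(2-heptyl-1,3-dioxolan-2-yl)-2-methylbut-2-en-1-ol | CCCCCCCC1(C/C=C(\C)CO)OCCO1 | intermediate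
7 | [(2R,3R)-3-[(2-heptyl-1,3-dioxolan-2-yl)methyl]-2-methyloxiran-2-yl]methanol | OC[C@@]1(C)O[C@@H]1CC2(CCCCCCC)OCCO2 | intermediate
8 | allylmagnesium bromide | C=CC[Mg]Br | starting material
9 | (2S,3S)-3-[(2-heptyl-1,3-dioxolan-2-yl)methyl]-2-methylhex-5-ene-1,2-diol | OC[C@@](C)(O)[C@@H](CC=C)CC1(CCCCCCC)OCCO1 | intermediate
10 | (2S,3S)-3-[(2-heptyl-1,3-dioxolan-2-yl)methyl]-2-methyl-1,2-bis(triethylsilyloxy)hex-5-ene | CC[Si](CC)(CC)OC[C@@](C)(O[Si](CC)(CC)CC)[C@@H](CC=C)CC1(CCCCCCC)OCCO1 | intermediate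
11 | (2S,3S)-3-[(2-heptyl-1,3-dioxolan-2-yl)methyl]-2-methyl-2-(triethylsilyloxy)hex-5-enal | O=C[C@@](C)(O[Si](CC)(CC)CC)[C@@H](CC=C)CC1(CCCCCCC)OCCO1 | intermediate
12 | ethyl acetate | CCOC(C)=O | starting material
13 | lithium 1-ethoxyethen-1-olate (lithium enolate of ethyl acetate) | C=C(O[Li])OCC | intermediate (not isolated)
14 | ethyl (4S,5S)-5-[(2-heptyl-1,3-dioxolan-2-yl)methyl]-3-hydroxy-4-methyl-4-(triethylsilyloxy)oct-7-enoate (C3 epimers) | CCOC(=O)CC(O)[C@@](C)(O[Si](CC)(CC)CC)[C@@H](CC=C)CC1(CCCCCCC)OCCO1 | intermediate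
15 | (4S,5S)-5-[(2-heptyl-1,3-dioxolan-2-yl)methyl]-4-methyl-4-(triethylsilyloxy)oct-7-ene-1,3-diol (C3 epimers) | OCCC(O)[C@@](C)(O[Si](CC)(CC)CC)[C@@H](CC=C)CC1(CCCCCCC)OCCO1 | intermediate
16 | (4S,5S)-5-[(2-heptyl-1,3-dioxolan-2-yl)methyl]-4-methyl-1,4-bis(triethylsilyloxy)oct-7-en-3-ol (C3 epimers) | CC[Si](CC)(CC)OCCC(O)[C@@](C)(O[Si](CC)(CC)CC)[C@@H](CC=C)CC1(CCCCCCC)OCCO1 | intermediate
17 | (4S,5S)-4-[(2-heptyl-1,3-dioxolan-2-yl)methyl]-5-methyl-5-(triethylsilyloxy)-6-[2-(triethylsilyloxy)ethyl]oxan-2-ol (lactol, epimers at C2 and C6) | CC[Si](CC)(CC)OCCC1[C@@](C)(O[Si](CC)(CC)CC)[C@@H](CC(O)O1)CC2(CCCCCCC)OCCO2 | intermediate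
18 | (E)-crotonaldehyde | C/C=C/C=O | starting material
19 | (3E)-1,1-dibromopenta-1,3-diene | C/C=C/C=C(Br)Br | intermediate
20 | lithium (3E)-pent-3-en-1-yn-1-ide | [Li]C#C/C=C/C | intermediate (not isolated)
21 | (4S,5S,10E)-5-[(2-heptyl-1,3-dioxolan-2-yl)methyl]-4-methyl-1,4-bis(triethylsilyloxy)dodec-10-en-8-yne-3,7-diol (epimers at C3 and C7) | CC[Si](CC)(CC)OCCC(O)[C@@](C)(O[Si](CC)(CC)CC)[C@@H](CC(O)C#C/C=C/C)CC1(CCCCCCC)OCCO1 | intermediate
22 | (4S,5S,10E)-5-[(2-heptyl-1,3-dioxolan-2-yl)methyl]-4-methyl-1,4-bis(triethylsilyloxy)dodec-10-en-8-yne-3,7-dione | CC[Si](CC)(CC)OCCC(=O)[C@@](C)(O[Si](CC)(CC)CC)[C@@H](CC(=O)C#C/C=C/C)CC1(CCCCCCC)OCCO1 | intermediate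
23 | (4S,5S,10E)-5-[(2-heptyl-1,3-dioxolan-2-yl)methyl]-1-hydroxy-4-methyl-4-(triethylsilyloxy)dodec-10-en-8-yne-3,7-dione | OCCC(=O)[C@@](C)(O[Si](CC)(CC)CC)[C@@H](CC(=O)C#C/C=C/C)CC1(CCCCCCC)OCCO1 | intermediate
24 | (5S,6S)-5-[(2-heptyl-1,3-dioxolan-2-yl)methyl]-3-hydroxy-2-(hydroxymethyl)-6-methyl-3-[(3E)-pent-3-en-1-yn-1-yl]-6-(triethylsilyloxy)cyclohexan-1-one (epimers at C2 and C3) | C/C=C/C#CC1(O)C(CO)C(=O)[C@@](C)(O[Si](CC)(CC)CC)[C@H](CC2(CCCCCCC)OCCO2)C1 | intermediate (not isolated)
25 | (5S,6S)-5-[(2-heptyl-1,3-dioxolan-2-yl)methyl]-2-(hydroxymethyl)-6-methyl-3-[(3E)-pent-3-en-1-yn-1-yl]-6-(triethylsilyloxy)cyclohex-2-en-1-one | C/C=C/C#CC1=C(CO)C(=O)[C@@](C)(O[Si](CC)(CC)CC)[C@H](CC2(CCCCCCC)OCCO2)C1 | intermediate (not isolated)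
26 | (6S,7S)-6-[(2-heptyl-1,3-dioxolan-2-yl)methyl]-7-methyl-3-[(1E)-prop-1-en-1-yl]-7-(triethylsilyloxy)-6,7-dihydro-1H-isochromen-8(5H)-one | C/C=C/C1=CC2=C(CO1)C(=O)[C@@](C)(O[Si](CC)(CC)CC)[C@H](CC3(CCCCCCC)OCCO3)C2 | intermediate
27 | (6S,7S)-7-hydroxy-7-methyl-6-(2-oxononyl)-3-[(1E)-prop-1-en-1-yl]-6,7-dihydro-1H-isochromen-8(5H)-one | C/C=C/C1=CC2=C(CO1)C(=O)[C@@](C)(O)[C@H](CC(=O)CCCCCCC)C2 | target

**Step count**
Total: 18 steps. Longest linear sequence: 17 steps (steps 1–12 and 14–18 from ethyl 3-oxodecanoate); step 13 is the one-step side branch.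

**Steps most likely to fail**

1. Step 17. Three things may go wrong:
   - acid-catalysed dehydration of the 3-hydroxypropanoyl unit to a vinyl ketone before ring B has closed;
   - slow addition of the hydroxyl across the alkyne, so that the enynone degrades or the dioxolane is hydrolysed by the water of condensation;
   - attack of oxygen at C4 instead of C3.

   Fallback, a stepwise closure that keeps the C1 oxygen silylated until ring B exists: setting out from diketone 22, an enolate aldol addition (LiN(SiMe3)2, THF, −78 °C) would give the silylated aldol adduct F1. Dehydration with the Burgess reagent would give the silylated enynone F2. HF·pyridine then frees the primary hydroxyl to give 25, isolated in this variant. Ring A is closed by π-acid-catalysed 6-endo-dig hydroalkoxylation (AgOTf or Ph3PAuNTf2, CH2Cl2, 23 °C), known for 2-en-4-yn-1-ols and 2-alkynylbenzyl alcohols, and the route is rejoined at 26.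

2. Step 14. The lactol may open incompletely, so that the acetylide acts only as a base. The lithium alkoxide at C8 may also take over the silyl group from the neighbouring tertiary oxygen. Fallback, which avoids a free C8 alkoxide: setting out from alcohol 16, Dess–Martin oxidation would give the ketone F3 and ozonolysis (O3; PPh3) the keto aldehyde F4. Chemoselective 1,2-addition of the alkynylcerium reagent (20 with CeCl3, THF, −78 °C, 1.2 equiv) to the aldehyde in the presence of the hindered α-quaternary ketone would give the hydroxy ketone F5. A second Dess–Martin oxidation rejoins the route at 22.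

3. Step 18. The dienol ether may be opened hydrolytically, or the liberated γ-hydroxy ketone may cyclise and dehydrate under acid, while the hindered tertiary silyl ether is still being cleaved. Fallback, which avoids aqueous mineral acid: setting out from 26, fluoride desilylation (HF·pyridine, THF, 23 °C) would give the hydroxy ketal F6. Neutral transketalisation of its dioxolane (I2 cat., acetone, 23 °C) arrives at 27.

**Further compounds**
F1 | step 17 | (5S,6S)-5-[(2-heptyl-1,3-dioxolan-2-yl)methyl]-3-hydroxy-6-methyl-3-[(3E)-pent-3-en-1-yn-1-yl]-6-(triethylsilyloxy)-2-[(triethylsilyloxy)methyl]cyclohexan-1-one | C/C=C/C#CC1(O)C(CO[Si](CC)(CC)CC)C(=O)[C@@](C)(O[Si](CC)(CC)CC)[C@H](CC2(CCCCCCC)OCCO2)C1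
F2 | step 17 | (5S,6S)-5-[(2-heptyl-1,3-dioxolan-2-yl)methyl]-6-methyl-3-[(3E)-pent-3-en-1-yn-1-yl]-6-(triethylsilyloxy)-2-[(triethylsilyloxy)methyl]cyclohex-2-en-1-one | C/C=C/C#CC1=C(CO[Si](CC)(CC)CC)C(=O)[C@@](C)(O[Si](CC)(CC)CC)[C@H](CC2(CCCCCCC)OCCO2)C1
F3 | step 14 | (4S,5S)-5-[(2-heptyl-1,3-dioxolan-2-yl)methyl]-4-methyl-1,4-bis(triethylsilyloxy)oct-7-en-3-one | CC[Si](CC)(CC)OCCC(=O)[C@@](C)(O[Si](CC)(CC)CC)[C@@H](CC=C)CC1(CCCCCCC)OCCO1
F4 | step 14 | (3S,4S)-3-[(2-heptyl-1,3-dioxolan-2-yl)methyl]-4-methyl-5-oxo-4,7-bis(triethylsilyloxy)heptanal | CC[Si](CC)(CC)OCCC(=O)[C@@](C)(O[Si](CC)(CC)CC)[C@@H](CC=O)CC1(CCCCCCC)OCCO1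
F5 | step 14 | (4S,5S,10E)-5-[(2-heptyl-1,3-dioxolan-2-yl)methyl]-7-hydroxy-4-methyl-1,4-bis(triethylsilyloxy)dodec-10-en-8-yn-3-one (C7 epimers) | CC[Si](CC)(CC)OCCC(=O)[C@@](C)(O[Si](CC)(CC)CC)[C@@H](CC(O)C#C/C=C/C)CC1(CCCCCCC)OCCO1
F6 | step 18 | (6S,7S)-6-[(2-heptyl-1,3-dioxolan-2-yl)methyl]-7-hydroxy-7-methyl-3-[(1E)-prop-1-en-1-yl]-6,7-dihydro-1H-isochromen-8(5H)-one | C/C=C/C1=CC2=C(CO1)C(=O)[C@@](C)(O)[C@H](CC3(CCCCCCC)OCCO3)C2
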